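(The data were computed for substances that don't exist, noise included.)

| flask | substrate | free catalyst | remark | time |
|---|---|---|---|---|
| north-west | 0.50 M | 12 mM | run made earlier |  |
| west | 0.50 M | 19 mM | run made earlier |  |
| flask | 0.50 M | 25 mM |  | 30 h |

| run | time / h | product / % | substrate / % |
|---|---|---|---|
| north-west | 1.50 | 50.9 | 0 |
| north-west | 5.00 | 69.5 | 0.5 |
| north-west | 8.00 | 68.5 | 0 |
| north-west | 12.0 | 69.8 | 0 |
| north-west | 20.0 | 69.7 | 0 |
| north-west | 25.0 | 69.9 | 1.0 |
| north-west | 30.0 | 69.7 | 0 |
| west | 2.50 | 74.7 | 0.4 |
| west | 4.00 | 75.2 | 0.5 |
| west | 6.00 | 76.7 | 0 |
| west | 8.00 | 78.4 | 0 |
| west | 12.0 | 79.3 | 1.4 |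
| west | 20.0 | 77.9 | 0 |
| west | 30.0 | 77.2 | 0 |

(scatter of a reading: 1 percentage point)

- which holds at 30 h: what has brought the reaction to rest, or that it has not come to rest (all of the substrate has reacted / it is still moving)
- how much product there is at 30 h, in percent of the substrate charged

- what was read earlier has a scatter of 1 percentage point, one standard deviation
- reactions considered so far: free catalyst + intermediate -> free catalyst + product; free catalyst + product -> spent catalyst; substrate -> intermediate
- the reaction counts as stopped when no species that holds the substrate changes by six tenths of a point or more over the second half of the time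

- The north-west run went flat early: product read 68.5% at 8.00 h and 69.7% at 30.0 h, so I gave the length of the run no weight.
- Substrate read 0% at 1.50 h, less than product at 50.9%, so I gave its rate little weight and expected the same end as the forecast.
- I divided the rate of making product by the rate of losing free catalyst, and time dropped out. With f as the share of substrate ever turned to product, I got −ln(1−f) − f = R·c(free catalyst)/c(substrate), both as charged, treating the product taken up as small.
- Here R is the selectivity factor: product made per free catalyst lost at equal c(intermediate) and c(product).
- I read each flat stretch as the end of free catalyst, each unit having taken one product, so f is product read plus the charge ratio. In the flask that ratio is 5.00%, which weighs heavily.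
- From 8.00 h on, north-west averaged 69.5%, so f = 71.9% and R = 23.0.
- West averaged 78.2%, so f = 82.0% and R = 23.5.
- Their mean, R = 23.3, gave a right side of 1.16 and so, by my reckoning, product 81.9% in the flask. The gap between the two R values is worth about 0.45 percentage points of product there.
- The forecast said all of the substrate has reacted and 83.3%, 1.4 points above mine, noting that “more catalyst reaches the plateau faster”.

The flask gave all of the substrate has reacted and 81.8%.

    free catalyst + intermediate → free catalyst + product (k = 0.940 /M/min)
    free catalyst + product → spent catalyst (k = 0.0400 /M/min)
    substrate → intermediate (k = 0.0660 /min)

- Read back, the flask's product gave R = 23.1, beside my 23.3. On the neighbour flask with 0.010 M of free catalyst, the same 23.3 gave a right side of 0.465 and product 66.3%, and that flask held 66.4%. The flask had come to rest: its largest change over the second half was 0 points, with free catalyst at 0% after 30.0 h. Left until 300 h, it still held 81.8% of product and 13.2% of intermediate.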